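## Analysis of the target

Numbering used here: hydrindenone atoms C1–C7a, chromane atoms primed, the linking methylene C1''.

- The target joins a 6-methoxy-2,8-dimethylchromane through C1'' on its C2' to C6 of a cis-fused 3a,7a-dimethyl-hexahydroinden-4-one. The six-membered ring is C3a–C4–C5–C6–C7–C7a, the five-membered ring is C1–C2–C3–C3a–C7a, and C5 carries a 2-hydroxy-2-methylpropyl group.
- There are three stereocentres, all fully substituted: C2' (R, oxygen-bearing) and the contiguous all-carbon pair C3a/C7a (S,S, methyls cis). C1'' and the sp2 carbon C6 separate the pair from C2', so no stereochemical information can pass between them. Both halves must be made as single enantiomers and then joined.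
- The enone C4(=O)–C5=C6 is tetrasubstituted. Its two alkene substituents are nearly alike, each a CH2 attached to an oxygen-bearing quaternary carbon, so any step that must tell C5 from C6 is delicate.
- The tertiary alcohol is γ to the ketone, which allows ring–chain hemiketal formation and acid-promoted dehydration.
- The C2'–O bond is β to C1'', a vinylogously enolisable position, so strong base can open the chromane by retro-oxa-Michael reaction and erase C2'.
- The hard part is the six-membered ring: a ketone flanked by two adjacent quaternary stereocentres on one side and a fully substituted alkene on the other.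
- The feature that invites the key move: C4, C3a, C7a and C7 are exactly the four carbons of a ketene/alkene cyclobutanone, and C5=C6 is what remains, an alkyne. Strain-release insertion of that alkyne into the C4–C7 bond builds the whole ring and joins the two halves in one operation.

## Retrosynthetic reasoning

**17 to 16 (C–O bond of the tertiary alcohol).** The alcohol is taken back to the isopropenyl group of enone 16, to be hydrated last in the Markovnikov sense under neutral radical conditions. An alkyne that already carried the tertiary alcohol would offer nickel two termini of equal bulk. As a methallyl group this terminus is planar and slim, which is the handle for regiocontrol in the key step.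

**16 to 15 + 10 (C4–C5 and C6–C7).** Both bonds are cut at once: enone 16 is the product of inserting the alkyne of enyne 10 into the acyl–CH2 bond of cyclobutanone 15. This cut is chosen because it removes the entire six-membered ring and leaves the quaternary pair in a precursor where a (2+2) cycloaddition sets it cis by construction. It also joins the two enantiopure halves under neutral conditions that cannot touch C2'. The forward reaction must cleave the CH2 side of the ketone, not the quaternary side, and must place the methallyl-bearing alkyne carbon next to the carbonyl.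

**15 to 14, 13, 12 and 11 (the quaternary pair).** Cyclobutanone 15 is the single enantiomer of racemate 13, separated through ketal 14 made with a C2-symmetric chiral diol. Racemate 13 comes from dichloroketone 12, the ketene (2+2) adduct of the symmetrical alkene 11. Both quaternary centres arise in that one cycloaddition. A resolution is accepted because the alkene offers a chiral catalyst only the difference between a methyl and a ring methylene, and because 13 is two steps from a commodity alkene.

**10 to 8, 7 and 6 (the alkyne).** The alkyne carbon attached to C1'' is the former ester carbon of 6, reached by reduction to aldehyde 7, dibromo-olefination to 8 and conversion to the acetylide 9. The methallyl group is attached to 9 by allylic substitution. The base-free olefination is chosen because aldehyde 7 is a β-aryloxy aldehyde.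

**6 to 5 (C2'–O and C1''–C(ester); sets C2').** The chromane ring, its quaternary stereocentre and the one-carbon handle are formed together by an enantioselective carbonylative Wacker cyclisation of phenol 5. The 1,1-disubstituted alkene guarantees that oxygen bonds to the substituted carbon and that the alkylpalladium has no β-hydrogen.

**5 to 2 and 1 (aryl–CH2–CH2 chain).** The homoallyl chain is cut at the benzylic C–C bond: a methallyl nucleophile adds to the o-quinone methide 4 released from the quaternised Mannich base 3. Mannich base 2 comes from phenol 1, whose only free ortho position is the one required.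

## Alternatives that were turned down

Alternative 1: The textbook cut is C5=C6, made by intramolecular aldol cyclodehydration of 1,5-diketone A1.
- A1 needs the cis-1,2-dimethylcyclopentane with two different acyl arms as a single enantiomer. It has no symmetry to exploit, so the two quaternary centres would be built by stepwise, stereocontrolled enolate chemistry over many steps.
- A1 is a β-aryloxy ketone. Enolisation toward C1'' under the condensation conditions opens the chromane by retro-oxa-Michael reaction and erodes C2'.
- A second six-membered aldol mode competes (the C1'' enolate onto the C4 carbonyl).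

Alternative 2: A De Mayo sequence, cutting C3a–C4 and C7a–C7. Irradiation of alkene 11 with the enol of 1,3-diketone A2, then retro-aldol fragmentation, would give A1 in one pot and create the quaternary pair and the diketone together.
- A2 has two enol tautomers, which lead to two constitutionally different diketones.
- The new quaternary pair forms with no facial bias from the remote C2', so a 1:1 pair of diastereomers differing only at distant centres is expected, with no handle for late separation.
- The electron-rich aryl ether is a competing chromophore.
- The route still ends in the base-sensitive condensation of Alternative 1.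

Alternative 3: The same nickel insertion, but with the chromane closed last (cut at C2'–O). Conjugated enyne A3, carrying the free phenol, would be inserted into 15 to give dienone A4, and the phenol would then add to A4 by intramolecular oxa-1,6-addition.
- The attraction is real: the alkenyl group fixes the orientation of the alkyne electronically.
- It was turned down because C2' would then be created last, as a fully substituted centre, by a reversible conjugate addition with no stereocentre nearby. An external catalyst would have to control a quaternary C–O bond formation for which no firm basis exists.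
- The risk of the route would then sit in two steps instead of one.

Key step: step 11

Remark: 12 and 13 are racemates (one enantiomer drawn). The enantiomer of the BOXAX ligand in step 3 is the one expected to give the R ester; the sense of induction must be confirmed on 6, and the antipodal ligand serves otherwise.

## Route

Step 1
Reactants: 1 4-methoxy-2-methylphenol
Product: 2 2-[(dimethylamino)methyl]-4-methoxy-6-methylphenol
Conditions: Me2NH (40% aq.), CH2O (37% aq.), EtOH, reflux
Reagents that add atoms: formaldehyde C=O; dimethylamine CNC
Why: Phenolic Mannich reaction; the iminium ion attacks the only free position ortho to the hydroxyl (para is blocked by OMe), so one regioisomer is expected.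

Step 2
Reactants: 2 2-[(dimethylamino)methyl]-4-methoxy-6-methylphenol
Product: 5 4-methoxy-2-methyl-6-(3-methylbut-3-en-1-yl)phenol, via benzyltrimethylammonium iodide 3 (not isolated), via o-quinone methide 4 (not isolated)
Conditions: MeI (1.05 equiv), THF, rt; volatiles removed; then 2-methylallylmagnesium chloride (3 equiv), THF, 0 °C to 50 °C; aq. HCl work-up
Reagents that add atoms: 2-methylallylmagnesium chloride C=C(C)C[Mg]Cl
Why: N-Methylation turns the amine into a leaving group; the first equivalent of Grignard reagent forms the phenoxide, which expels trimethylamine to give o-quinone methide 4, and a second equivalent adds 1,4 to its exocyclic methylene and restores the aromatic ring (o-quinone methide alkylation). The methallyl nucleophile is symmetrical, so allylic transposition is of no consequence.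

Step 3
Reactants: 5 4-methoxy-2-methyl-6-(3-methylbut-3-en-1-yl)phenol
Product: 6 methyl 2-[(2R)-6-methoxy-2,8-dimethylchroman-2-yl]acetate
Conditions: Pd(OCOCF3)2 (5 mol %), (R,R)-Bn-BOXAX [2,2'-bis(4-benzyl-4,5-dihydrooxazol-2-yl)-1,1'-binaphthyl] (20 mol %), p-benzoquinone (4 equiv), CO (1 atm), MeOH, rt
Reagents that add atoms: carbon monoxide [C-]#[O+]; methanol CO
Why: Enantioselective domino Wacker cyclisation/carbonylation: divalent palladium on the chiral bis(oxazoline) activates the 1,1-disubstituted alkene, the phenol adds 6-exo-trig to the substituted carbon and sets C2, and the neopentyl-type alkylpalladium, which has no β-hydrogen, inserts CO and is cleaved by methanol. Benzoquinone reoxidises zerovalent palladium; the configuration of C2 is controlled by the ligand, which differentiates the alkene faces in the oxypalladation.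

Step 4
Reactants: 6 methyl 2-[(2R)-6-methoxy-2,8-dimethylchroman-2-yl]acetate
Product: 7 2-[(2R)-6-methoxy-2,8-dimethylchroman-2-yl]acetaldehyde
Conditions: i-Bu2AlH (1.05 equiv), CH2Cl2, −78 °C; Rochelle salt work-up; used crude
Reagents that add atoms: none
Why: Partial ester reduction stops at the tetrahedral aluminate at low temperature and releases the aldehyde only on work-up. The neutral tartrate work-up avoids the base that would open the β-aryloxy aldehyde by retro-oxa-Michael reaction.

Step 5
Reactants: 7 2-[(2R)-6-methoxy-2,8-dimethylchroman-2-yl]acetaldehyde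
Product: 8 (2R)-2-(3,3-dibromoprop-2-en-1-yl)-6-methoxy-2,8-dimethylchromane
Conditions: CBr4 (2 equiv), PPh3 (2 equiv), Zn dust (2 equiv), CH2Cl2, rt (ylide preformed); then 7, 0 °C to rt
Reagents that add atoms: carbon tetrabromide BrC(Br)(Br)Br
Why: First stage of the Corey–Fuchs sequence, a Wittig reaction with the preformed dibromomethylene ylide. No base is present, which protects the β-aryloxy aldehyde and C2.

Step 6
Reactants: 8 (2R)-2-(3,3-dibromoprop-2-en-1-yl)-6-methoxy-2,8-dimethylchromane
Product: 10 (2R)-6-methoxy-2,8-dimethyl-2-(5-methylhex-5-en-2-yn-1-yl)chromane, via lithium acetylide 9 (not isolated)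
Conditions: n-BuLi (2.2 equiv), THF, −78 °C to 0 °C; then CuBr·SMe2 (20 mol %), 3-bromo-2-methylpropene, −20 °C to rt
Reagents that add atoms: 3-bromo-2-methylpropene C=C(C)CBr
Why: Second stage of the Corey–Fuchs sequence: bromine–lithium exchange, α-elimination and Fritsch–Buttenberg–Wiechell 1,2-shift give the alkyne, which is deprotonated in place to acetylide 9. Copper-catalysed allylic substitution on the symmetrical methallyl bromide then gives the skipped enyne.

Step 7
Reactants: 11 1,2-dimethylcyclopentene
Product: 12 rac-(1R,5S)-7,7-dichloro-1,5-dimethylbicyclo[3.2.0]heptan-6-one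
Conditions: Cl3CCOCl, Zn–Cu couple, POCl3, Et2O, reflux
Reagents that add atoms: trichloroacetyl chloride O=C(Cl)C(Cl)(Cl)Cl
Why: Thermal (2+2) cycloaddition of dichloroketene, generated in the flask by zinc dechlorination of the acid chloride, with the electron-rich tetrasubstituted alkene. Suprafacial addition to the alkene sets both quaternary centres cis in one operation, as a racemate.

Step 8
Reactants: 12 rac-(1R,5S)-7,7-dichloro-1,5-dimethylbicyclo[3.2.0]heptan-6-one
Product: 13 rac-(1S,5S)-1,5-dimethylbicyclo[3.2.0]heptan-6-one
Conditions: Zn dust, AcOH, 60 °C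
Reagents that add atoms: none
Why: Reductive dechlorination of the α,α-dichloroketone through zinc enolates; the quaternary centres are not affected.

Step 9
Reactants: 13 rac-(1S,5S)-1,5-dimethylbicyclo[3.2.0]heptan-6-one
Product: 14 (1S,5S,4'R,5'R)-1,5-dimethyl-4',5'-diphenylspiro[bicyclo[3.2.0]heptane-6,2'-[1,3]dioxolane]
Conditions: (R,R)-hydrobenzoin (1.1 equiv), TsOH·H2O (cat.), toluene, reflux, Dean–Stark; diastereomers separated by chromatography or crystallisation
Reagents that add atoms: (1R,2R)-1,2-diphenylethane-1,2-diol O[C@H](c1ccccc1)[C@H](O)c1ccccc1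
Why: Acid-catalysed ketalisation, helped by strain relief at the four-membered carbonyl. The diol is C2-symmetric, so no new stereocentre arises and exactly two diastereomers should form; the wanted one is assigned by X-ray diffraction against the known diol configuration.

Step 10
Reactants: 14 (1S,5S,4'R,5'R)-1,5-dimethyl-4',5'-diphenylspiro[bicyclo[3.2.0]heptane-6,2'-[1,3]dioxolane]
Product: 15 (1S,5S)-1,5-dimethylbicyclo[3.2.0]heptan-6-one
Conditions: H2 (1 atm), Pd(OH)2/C, EtOAc, rt
Reagents that add atoms: none
Why: Hydrogenolysis of the two benzylic C–O bonds releases the ketone under neutral conditions; the ring stereocentres are untouched.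

Step 11
Reactants: 15 (1S,5S)-1,5-dimethylbicyclo[3.2.0]heptan-6-one; 10 (2R)-6-methoxy-2,8-dimethyl-2-(5-methylhex-5-en-2-yn-1-yl)chromane
Product: 16 (3aS,7aS)-6-{[(2R)-6-methoxy-2,8-dimethylchroman-2-yl]methyl}-3a,7a-dimethyl-5-(2-methylprop-2-en-1-yl)-1,2,3,3a,7,7a-hexahydro-4H-inden-4-one
Conditions: Ni(cod)2 (10 mol %), PCy3 (20 mol %), toluene, 100 °C; 15 (2 equiv), slow addition of 10
Reagents that add atoms: none
Why: Nickel-catalysed intermolecular alkyne insertion into a cyclobutanone (formal (4+2), two-carbon ring expansion): zerovalent nickel couples the carbonyl of 15 and the alkyne of 10 oxidatively to a spiro oxanickelacyclopentene, β-carbon elimination opens the strained four-membered ring, and reductive elimination from the seven-membered nickelacycle closes the cyclohexenone, forming C4–C5 and C6–C7. The closest known reaction type is this same nickel/trialkylphosphine coupling of cyclobutanones with internal dialkyl alkynes. The six-membered ring is closed by ring expansion (two carbons inserted into the acyl–CH2 bond), not by cyclisation of an open chain, so no Baldwin mode applies; the five-membered ring is untouched. No stereocentre is created: C3a and C7a are carried over from 15 with retention, because none of their bonds is broken and both are quaternary, and C2' sees only neutral conditions. Selectivity 1, which ring bond cleaves: β-carbon elimination must transfer the CH2 carbon (C7 of 15) and not the quaternary C5; this is secured because a primary alkyl–nickel bond is stronger and far less hindered than a tertiary one. Selectivity 2, orientation of the alkyne: the bond to the hindered, α-quaternary carbonyl carbon must form at the alkyne carbon bearing the slim, planar methallyl group while the neopentyl-type chromanylmethyl terminus stays on nickel; this steric difference is the reason the tertiary alcohol is carried as an alkene. Selectivity 3, insertion against alkyne oligomerisation: 15 is cheap and used in excess, and 10 is added slowly.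

Step 12
Reactants: 16 (3aS,7aS)-6-{[(2R)-6-methoxy-2,8-dimethylchroman-2-yl]methyl}-3a,7a-dimethyl-5-(2-methylprop-2-en-1-yl)-1,2,3,3a,7,7a-hexahydro-4H-inden-4-one
Product: 17 (3aS,7aS)-5-(2-hydroxy-2-methylpropyl)-6-{[(2R)-6-methoxy-2,8-dimethylchroman-2-yl]methyl}-3a,7a-dimethyl-1,2,3,3a,7,7a-hexahydro-4H-inden-4-one
Conditions: Co(acac)2 (20 mol %), PhSiH3 (2.5 equiv), O2 (1 atm), THF/i-PrOH, 0 °C to rt
Reagents that add atoms: dioxygen O=O
Why: Mukaiyama hydration by hydrogen-atom transfer: the cobalt hydride formed from Co(acac)2 and the silane delivers a hydrogen atom to the 1,1-disubstituted alkene, and the tertiary radical is trapped by O2 and reduced to the tertiary alcohol (Markovnikov). The electron-poor, tetrasubstituted enone alkene should be far slower in hydrogen-atom transfer, and the neutral conditions spare C2' and the new γ-hydroxy ketone.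

## Compound list

1 | 4-methoxy-2-methylphenol | COc1ccc(O)c(C)c1 | starting material
2 | 2-[(dimethylamino)methyl]-4-methoxy-6-methylphenol | CN(C)Cc1cc(OC)cc(C)c1O | intermediate
3 | (2-hydroxy-5-methoxy-3-methylbenzyl)trimethylammonium iodide | C[N+](C)(C)Cc1cc(OC)cc(C)c1O.[I-] | intermediate
4 | 4-methoxy-2-methyl-6-methylidenecyclohexa-2,4-dien-1-one | O=C1C(C)=CC(OC)=CC1=C | intermediate
5 | 4-methoxy-2-methyl-6-(3-methylbut-3-en-1-yl)phenol | C=C(C)CCc1cc(OC)cc(C)c1O | intermediate
6 | methyl 2-[(2R)-6-methoxy-2,8-dimethylchroman-2-yl]acetate | COc1cc(C)c2c(c1)CC[C@](C)(CC(=O)OC)O2 | intermediate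
7 | 2-[(2R)-6-methoxy-2,8-dimethylchroman-2-yl]acetaldehyde | COc1cc(C)c2c(c1)CC[C@](C)(CC=O)O2 | intermediate
8 | (2R)-2-(3,3-dibromoprop-2-en-1-yl)-6-methoxy-2,8-dimethylchromane | COc1cc(C)c2c(c1)CC[C@](C)(CC=C(Br)Br)O2 | intermediate
9 | lithium acetylide of (2R)-6-methoxy-2,8-dimethyl-2-(prop-2-yn-1-yl)chromane | COc1cc(C)c2c(c1)CC[C@](C)(CC#C[Li])O2 | intermediate
10 | (2R)-6-methoxy-2,8-dimethyl-2-(5-methylhex-5-en-2-yn-1-yl)chromane | COc1cc(C)c2c(c1)CC[C@](C)(CC#CCC(C)=C)O2 | intermediate
11 | 1,2-dimethylcyclopentene | CC1=C(C)CCC1 | starting material
12 | rac-(1R,5S)-7,7-dichloro-1,5-dimethylbicyclo[3.2.0]heptan-6-one (racemate, one enantiomer drawn) | O=C1[C@@]2(C)CCC[C@@]2(C)C1(Cl)Cl | intermediate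
13 | rac-(1S,5S)-1,5-dimethylbicyclo[3.2.0]heptan-6-one (racemate, one enantiomer drawn) | O=C1[C@@]2(C)CCC[C@@]2(C)C1 | intermediate
14 | (1S,5S,4'R,5'R)-1,5-dimethyl-4',5'-diphenylspiro[bicyclo[3.2.0]heptane-6,2'-[1,3]dioxolane] | O1[C@H](c3ccccc3)[C@@H](c3ccccc3)OC14[C@@]2(C)CCC[C@@]2(C)C4 | intermediate
15 | (1S,5S)-1,5-dimethylbicyclo[3.2.0]heptan-6-one | O=C1[C@@]2(C)CCC[C@@]2(C)C1 | intermediate
16 | (3aS,7aS)-6-{[(2R)-6-methoxy-2,8-dimethylchroman-2-yl]methyl}-3a,7a-dimethyl-5-(2-methylprop-2-en-1-yl)-1,2,3,3a,7,7a-hexahydro-4H-inden-4-one | COc1cc(C)c2c(c1)CC[C@](C)(CC1=C(CC(C)=C)C(=O)[C@@]3(C)CCC[C@@]3(C)C1)O2 | intermediate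
17 | (3aS,7aS)-5-(2-hydroxy-2-methylpropyl)-6-{[(2R)-6-methoxy-2,8-dimethylchroman-2-yl]methyl}-3a,7a-dimethyl-1,2,3,3a,7,7a-hexahydro-4H-inden-4-one | COc1cc(C)c2c(c1)CC[C@](C)(CC1=C(CC(C)(C)O)C(=O)[C@@]3(C)CCC[C@@]3(C)C1)O2 | target

## Step count and least certain steps

Total: 12 steps. Longest linear sequence: 8 steps (steps 1, 2, 3, 4, 5, 6, 11, 12); the cyclobutanone branch (steps 7 to 10) is 4 steps.

**Step 11 (key step).**
- Most likely failure: oxidative coupling at the α-quaternary carbonyl of 15 is slow, so that oligomerisation of the alkyne outruns insertion.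
- Second failure: partial loss of alkyne orientation, because both termini are primary at the propargylic carbon and differ only one atom further out.
- Fallback, from 15 and 7, returning at 16, fixing the same two bonds one at a time:
  - The lithium enolate of 15 (LDA, THF, −78 °C; C7 is the only enolisable position) is added to aldehyde 7 to give the aldol adduct (1S,5S)-7-{1-hydroxy-2-[(2R)-6-methoxy-2,8-dimethylchroman-2-yl]ethyl}-1,5-dimethylbicyclo[3.2.0]heptan-6-one F1.
  - Excess 3-methylbut-3-en-1-ylmagnesium bromide with CeCl3 adds to the strained carbonyl to give the diol (1S,5S)-7-{1-hydroxy-2-[(2R)-6-methoxy-2,8-dimethylchroman-2-yl]ethyl}-1,5-dimethyl-6-(3-methylbut-3-en-1-yl)bicyclo[3.2.0]heptan-6-ol F2.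
  - Dess–Martin oxidation of the secondary alcohol gives the 2-acylcyclobutanol 1-[(1S,5S)-6-hydroxy-1,5-dimethyl-6-(3-methylbut-3-en-1-yl)bicyclo[3.2.0]heptan-7-yl]-2-[(2R)-6-methoxy-2,8-dimethylchroman-2-yl]ethan-1-one F3.
  - Catalytic base opens F3 by strain-driven retro-aldol fragmentation (the De Mayo mode) to the 1,5-diketone 1-[cis-2-{3-[(2R)-6-methoxy-2,8-dimethylchroman-2-yl]-2-oxopropyl}-1,2-dimethylcyclopentyl]-4-methylpent-4-en-1-one F4, with the ring configuration of 15.
  - Acid-mediated aldol cyclodehydration (TsOH, benzene, Dean–Stark) closes F4 to 16.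
  - The configurations at C7, C6 and the side-chain carbinol of F1 to F3 are immaterial, because all are destroyed. The price is four more steps and a passage through β-aryloxy ketones, which is why acid is used for the last closure.

**Step 9.**
- Most likely failure: co-elution and co-crystallisation of the two ketals, because the enantiomers of 13 differ only in which side of the four-membered ring carries the carbonyl.
- Fallback, from 13, returning at 15:
  - Lithiated (S)-N,S-dimethyl-S-phenylsulfoximine (n-BuLi, THF, −78 °C) is added to the carbonyl to give the β-hydroxysulfoximine adduct of the (1S,5S) ketone, (S)-S-{[(1S,5S)-6-hydroxy-1,5-dimethylbicyclo[3.2.0]heptan-6-yl]methyl}-N-methyl-S-phenylsulfoximine F5.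
  - F5 is separated from its diastereomer by chromatography, with the polar, UV-active sulfoximine as handle.
  - Thermolysis (toluene, 130 °C) reverses the addition and distils out 15.

**Step 3.**
- Most likely failure: insufficient facial discrimination in the oxypalladation for this aryl substitution pattern, or a sense of induction opposite to the one expected.
- Fallback, from 5, returning at 6:
  - The same carbonylative cyclisation is run without the chiral ligand (Pd(OCOCF3)2, benzoquinone, CO, MeOH) to give racemic methyl 2-(6-methoxy-2,8-dimethylchroman-2-yl)acetate F6.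
  - The enantiomers are separated by preparative chromatography on a chiral stationary phase, and the R enantiomer is 6.

**Step 2.**
- Most likely failure: oligomerisation of the o-quinone methide before the Grignard reagent captures it, or incomplete quaternisation.
- Fallback, from 1, returning at 5, by a stepwise chain construction:
  - Magnesium-mediated ortho-formylation (MgCl2, Et3N, paraformaldehyde, MeCN, reflux) gives 2-hydroxy-5-methoxy-3-methylbenzaldehyde F7.
  - Claisen–Schmidt condensation with acetone (aq. NaOH) gives (E)-4-(2-hydroxy-5-methoxy-3-methylphenyl)but-3-en-2-one F8.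
  - Hydrogenation (H2, Pd/C, EtOAc) gives 4-(2-hydroxy-5-methoxy-3-methylphenyl)butan-2-one F9.
  - Wittig methylenation (Ph3PCH3Br, KOt-Bu, 3 equiv, THF) gives 5.

## Further compounds

F1 | step 11 | (1S,5S)-7-{1-hydroxy-2-[(2R)-6-methoxy-2,8-dimethylchroman-2-yl]ethyl}-1,5-dimethylbicyclo[3.2.0]heptan-6-one (mixture at C7 and the carbinol carbon) | COc1cc(C)c2c(c1)CC[C@](C)(CC(O)C1C(=O)[C@@]3(C)CCC[C@]31C)O2
F2 | step 11 | (1S,5S)-7-{1-hydroxy-2-[(2R)-6-methoxy-2,8-dimethylchroman-2-yl]ethyl}-1,5-dimethyl-6-(3-methylbut-3-en-1-yl)bicyclo[3.2.0]heptan-6-ol (mixture at C6, C7 and the carbinol carbon) | COc1cc(C)c2c(c1)CC[C@](C)(CC(O)C1C(O)(CCC(C)=C)[C@@]3(C)CCC[C@]31C)O2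
F3 | step 11 | 1-[(1S,5S)-6-hydroxy-1,5-dimethyl-6-(3-methylbut-3-en-1-yl)bicyclo[3.2.0]heptan-7-yl]-2-[(2R)-6-methoxy-2,8-dimethylchroman-2-yl]ethan-1-one (mixture at C6 and C7) | COc1cc(C)c2c(c1)CC[C@](C)(CC(=O)C1C(O)(CCC(C)=C)[C@@]3(C)CCC[C@]31C)O2
F4 | step 11 | 1-[cis-2-{3-[(2R)-6-methoxy-2,8-dimethylchroman-2-yl]-2-oxopropyl}-1,2-dimethylcyclopentyl]-4-methylpent-4-en-1-one (ring configuration as in 15) | COc1cc(C)c2c(c1)CC[C@](C)(CC(=O)C[C@]1(C)CCC[C@]1(C)C(=O)CCC(C)=C)O2
F5 | step 9 | (S)-S-{[(1S,5S)-6-hydroxy-1,5-dimethylbicyclo[3.2.0]heptan-6-yl]methyl}-N-methyl-S-phenylsulfoximine (carbinol configuration not assigned) | OC1(C[S@@](=O)(=NC)c2ccccc2)[C@@]3(C)CCC[C@@]3(C)C1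
F6 | step 3 | racemic methyl 2-(6-methoxy-2,8-dimethylchroman-2-yl)acetate | COc1cc(C)c2c(c1)CCC(C)(CC(=O)OC)O2
F7 | step 2 | 2-hydroxy-5-methoxy-3-methylbenzaldehyde | COc1cc(C)c(O)c(C=O)c1
F8 | step 2 | (E)-4-(2-hydroxy-5-methoxy-3-methylphenyl)but-3-en-2-one | COc1cc(C)c(O)c(/C=C/C(C)=O)c1
F9 | step 2 | 4-(2-hydroxy-5-methoxy-3-methylphenyl)butan-2-one | COc1cc(C)c(O)c(CCC(C)=O)c1
A1 | alternative 1 | 1-[cis-2-{3-[(2R)-6-methoxy-2,8-dimethylchroman-2-yl]-2-oxopropyl}-1,2-dimethylcyclopentyl]-4-hydroxy-4-methylpentan-1-one (ring configuration as in 15) | COc1cc(C)c2c(c1)CC[C@](C)(CC(=O)C[C@]1(C)CCC[C@]1(C)C(=O)CCC(C)(C)O)O2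
A2 | alternative 2 | 7-hydroxy-1-[(2R)-6-methoxy-2,8-dimethylchroman-2-yl]-7-methyloctane-2,4-dione | COc1cc(C)c2c(c1)CC[C@](C)(CC(=O)CC(=O)CCC(C)(C)O)O2
A3 | alternative 3 | (E)-9-(2-hydroxy-5-methoxy-3-methylphenyl)-2,7-dimethylnon-6-en-4-yn-2-ol | COc1cc(C)c(O)c(CC/C(C)=C/C#CCC(C)(C)O)c1
A4 | alternative 3 | (3aS,7aS)-6-[(1E)-4-(2-hydroxy-5-methoxy-3-methylphenyl)-2-methylbut-1-en-1-yl]-5-(2-hydroxy-2-methylpropyl)-3a,7a-dimethyl-1,2,3,3a,7,7a-hexahydro-4H-inden-4-one | COc1cc(C)c(O)c(CC/C(C)=C/C2=C(CC(C)(C)O)C(=O)[C@@]3(C)CCC[C@@]3(C)C2)c1
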